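In a one-step world a reagent with one first-order rival hands a fixed share of itself to the useful step whatever its charge, but in this flask the activator also pairs off, a loss that grows with its own level, so that share changes during the run.

starting material 0.020 M; activator 0.0180 M; time 2.5 d

    starting material + activated form → open dimer (k1 = 0.130 M⁻¹ s⁻¹)
    activated form → side product (k2 = 0.00176 s⁻¹)
    2 activator → homo dimer (k3 = 0.0476 M⁻¹ s⁻¹)
    activated form → ring (k4 = 0.00360 s⁻¹)
    activator → decomposed reagent (k5 = 6.01 × 10⁻⁴ s⁻¹)
    starting material + activator → activated form (k6 = 0.0267 M⁻¹ s⁻¹)

- percent here means starting material units held: one open dimer counts as two
- a step written with two of one species runs at k times the square of its concentration and takes two of it each time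
- the reaction counts as stopped when no species that holds the starting material changes by six tenths of a point or more over the second half of the time
- run time (flask): 2.5 d

- why nothing more happens at 2.5 d, or that something still does (it is still moving / all of the starting material has reacted / the activator has run out first)
- share of the starting material used up at 2.5 d
- ring at 2.5 d, in percent of the starting material charged
- open dimer at 2.5 d, in percent of the starting material charged

I write a for the starting material and b for the activator, each as a fraction of its own charge. Pairing takes each activator at a rate proportional to b, while activation and decomposition together take it at a steady rate as long as a holds, so I call the crossing fraction the level of b at which these two rates are equal: 0.662 with a at one, which is lower than the starting b of one. Integrating b downward gives the activated share of the charged starting material: the activation constant over the pairing constant per activator, times a, times the logarithm of one plus the inverse crossing fraction, here 0.258.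

Now the settings. The activator's half-life by decomposition alone, 0.32 h, is far shorter than the 2.5 d allowed, so I expect more time to add nothing. A larger activator charge raises that share by a logarithm, not in proportion. A larger starting material charge lifts the crossing fraction and also the capture, the share of activated form taken by starting material, 0.327 at a of one.

Each activated unit uses one starting material and each captured one a second, so the first pass uses 34.2%, and I put a at its midpoint, 0.829. The second pass gives an activated share of 0.226 and a capture of 0.287. I commit to the activator as limiting reagent, with 29.1% used up, ring 10.8% and open dimer 13.0%.

The forecast says the activator has run out first, with 29.5% used up, ring 11.6% and open dimer 12.2%, holding that “only about a quarter of the starting material is ever activated”; its ring stands higher than mine and its open dimer lower.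

The simulation gives the activator has run out first, with 0% of it left at 2.50 d, 29.7% used up, ring 11.1% and open dimer 13.3%. With the 70% of starting material left, the midpoint a gives this flask an activated share of 23.0%, and ring and side product, with each open dimer counted as one activated unit, hold 23.1%. The neighbour flask with 0.072 M of activator has its crossing at 0.166 of its own charge; the same reckoning gives 42.7%, and it holds 42.3%, with 52.7% used up. The first flask is at rest, moving 0 percentage points over the second half of the time: at 25.0 d it shows 29.7% used up, ring 11.1% and open dimer 13.3%.

All constants were set for the occasion; the result is computed.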